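## Retrosynthetic overview
- The last event is acidolysis of a tert-butyl ester on the B-ring carboxyl group.
- Key disconnection: the depside is cut at the O–C(aryl) bond, not at the usual acyl–O bond. The A-ring keto acid acts as O-nucleophile and is joined to a B-ring 4-iodoarene by nickel/photosensitised C–O cross-coupling.
- B-ring iodide: C4 is selected by sterically controlled Ir C–H borylation/iododeboronation of tert-butyl 2-methoxy-6-pentylbenzoate, itself made by lateral butylation of the 6-methyl ester. No resorcinol has to be differentiated.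
- A-ring acid: lateral acylation of the methyl everninate dianion with the hexanoyl Weinreb amide, then saponification.
- Rings: none is formed. Both benzene rings are bought (methyl orsellinate and 2-methoxy-6-methylbenzoic acid) and only decorated.

Assumption: the target SMILES holds no stereocentre and no stereogenic double bond, so confluentic acid is achiral and the "single enantiomer" request needs no stereocontrol.

## Route

Step 1
Reactants: 1 methyl orsellinate (methyl 2,4-dihydroxy-6-methylbenzoate)
Product: 2 methyl everninate (methyl 2-hydroxy-4-methoxy-6-methylbenzoate)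
Conditions: MeI (1.05 equiv), K2CO3 (1.1 equiv), acetone, reflux
Reagents that add atoms: iodomethane, CI
Why: Williamson O-methylation, in which the 2-OH is hydrogen-bonded to the ester carbonyl and so is far less acidic and nucleophilic, and one equivalent of MeI therefore alkylates only the free 4-OH.

Step 2
Reactants: 3 hexanoyl chloride
Product: 4 N-methoxy-N-methylhexanamide (Weinreb amide)
Conditions: MeNH(OMe)·HCl (1.1 equiv), K2CO3 (2.5 equiv), CH2Cl2/H2O, 0 °C → rt
Reagents that add atoms: N,O-dimethylhydroxylamine hydrochloride, CNOC.Cl
Why: Schotten–Baumann N-acylation, in which the aqueous carbonate takes up both equivalents of HCl and the acid chloride reacts faster with the free amine than with water.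

Step 3
Reactants: 2 methyl everninate; 4 N-methoxy-N-methylhexanamide
Product: 7 methyl 2-hydroxy-4-methoxy-6-(2-oxoheptyl)benzoate, via dilithio dianion 5 (not isolated), via tetrahedral lithium adduct 6 (not isolated)
Conditions: LDA (2.2 equiv), THF, −78 °C, 1 h; then 4 (1.2 equiv), −78 → −30 °C; 1 M HCl quench, 0 °C
Reagents that add atoms: LDA, [Li]N(C(C)C)C(C)C (lithium, present only in 5 and 6)
Why: Lateral (benzylic) lithiation followed by Weinreb ketone synthesis, in which the first equivalent of base forms a phenoxide that shields the ester, the second removes the ester-acidified ortho-methyl proton, and the chelated adduct 6 (a transient racemic centre, lost on quench) stops the acylation at the ketone stage.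

Step 4
Reactants: 7 methyl 2-hydroxy-4-methoxy-6-(2-oxoheptyl)benzoate
Product: 9 2-hydroxy-4-methoxy-6-(2-oxoheptyl)benzoic acid, via dipotassium salt 8 (not isolated)
Conditions: KOH (6 equiv), DMSO/H2O 4:1, 80 °C; then ice, 1 M HCl to pH 2, 0 °C
Reagents that add atoms: potassium hydroxide, [K+].[OH-] (oxygen of the new carboxyl group; potassium present only in 8)
Why: Saponification (BAc2) with poorly solvated hydroxide overcomes the two ortho groups, the open dianion is the stable form in base, and cold acidification frees the keto acid without the heat or strong acid that would cause decarboxylation or enol-lactonisation.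

Step 5
Reactants: 10 2-methoxy-6-methylbenzoic acid
Product: 11 tert-butyl 2-methoxy-6-methylbenzoate
Conditions: Me2NCH(Ot-Bu)2 (4 equiv), toluene, 80 °C
Reagents that add atoms: N,N-dimethylformamide di-tert-butyl acetal, CN(C)C(OC(C)(C)C)OC(C)(C)C
Why: O-tert-butylation of the carboxylate by the acetal-derived alkoxyiminium ion forms the alkyl–oxygen bond, so the two ortho substituents that block ordinary acyl-transfer esterification do not matter.

Step 6
Reactants: 11 tert-butyl 2-methoxy-6-methylbenzoate
Product: 13 tert-butyl 2-methoxy-6-pentylbenzoate, via benzylic lithium compound 12 (not isolated)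
Conditions: LDA (1.2 equiv), THF, −78 °C; n-BuI (1.5 equiv), −78 → 0 °C
Reagents that add atoms: 1-iodobutane, CCCCI; LDA, [Li]N(C(C)C)C(C)C (lithium, present only in 12)
Why: Lateral lithiation and SN2 alkylation, in which the ester-stabilised benzylic anion forms cleanly because the bulky tert-butyl ester resists self-condensation, and the primary iodide extends the methyl group to pentyl.

Step 7
Reactants: 13 tert-butyl 2-methoxy-6-pentylbenzoate
Product: 15 tert-butyl 4-iodo-2-methoxy-6-pentylbenzoate, via aryl pinacol boronate 14 (not isolated)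
Conditions: [Ir(OMe)(cod)]2 (1.5 mol %), dtbpy (3 mol %), B2pin2 (1.0 equiv), THF, 80 °C; evaporate; CuI (10 mol %), 1,10-phenanthroline (20 mol %), KI (1.5 equiv), MeOH/H2O 4:1, air, 80 °C
Reagents that add atoms: bis(pinacolato)diboron, CC1(C)OB(OC1(C)C)B1OC(C)(C)C(C)(C)O1 (Bpin, present only in 14); potassium iodide, [K+].[I-]
Why: Sterically controlled iridium-catalysed C–H borylation (Hartwig–Miyaura type) reaches only C4–H, the one ring hydrogen without an ortho neighbour, and copper-catalysed aerobic iododeboronation replaces boron ipso through an aryl–copper species under non-acidic conditions that the tert-butyl ester survives.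

Step 8
Reactants: 9 2-hydroxy-4-methoxy-6-(2-oxoheptyl)benzoic acid (1.3 equiv); 15 tert-butyl 4-iodo-2-methoxy-6-pentylbenzoate
Product: 16 tert-butyl confluentate (tert-butyl 4-[2-hydroxy-4-methoxy-6-(2-oxoheptyl)benzoyloxy]-2-methoxy-6-pentylbenzoate)
Conditions: Ir(ppy)3 (1 mol %), NiBr2·glyme (10 mol %), dtbbpy (10 mol %), t-BuNH-i-Pr (2 equiv), degassed DMF, 450 nm LEDs, 25 °C
Reagents that add atoms: none
Why: Nickel/photosensitiser dual-catalysed C(sp2)–O cross-coupling of a carboxylic acid with an aryl halide forms the depside O–aryl bond at room temperature by oxidative addition of the unhindered, ester-activated C4–I bond, carboxylate exchange at Ni(II) and energy-transfer-triggered reductive elimination, so acid 9 reacts only as a nucleophile (no acyl activation, hence no enol-lactonisation onto the ketone and no penalty from its two ortho groups) while the hydrogen-bonded 2-OH stays protonated under the hindered amine base.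

Step 9
Reactants: 16 tert-butyl confluentate
Product: 17 confluentic acid (4-[2-hydroxy-4-methoxy-6-(2-oxoheptyl)benzoyloxy]-2-methoxy-6-pentylbenzoic acid)
Conditions: TFA/CH2Cl2 1:3, 0 °C → rt, 2 h, N2 sweep
Reagents that add atoms: none
Why: Acidolysis (AAL1) of the tert-butyl ester is sped up by strain relief at the di-ortho-substituted carboxyl group, and it leaves the aryl ester, ketone, phenol and methyl ethers untouched because none of them can leave as a stabilised cation.

## Compound list
1 | methyl orsellinate (methyl 2,4-dihydroxy-6-methylbenzoate) | COC(=O)c1c(C)cc(O)cc1O | starting material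
2 | methyl everninate (methyl 2-hydroxy-4-methoxy-6-methylbenzoate) | COC(=O)c1c(C)cc(OC)cc1O | intermediate
3 | hexanoyl chloride | CCCCCC(=O)Cl | starting material
4 | N-methoxy-N-methylhexanamide | CCCCCC(=O)N(C)OC | intermediate
5 | dilithio dianion of 2 (lithium phenoxide plus benzylic lithium) | [Li]Cc1cc(OC)cc(O[Li])c1C(=O)OC | intermediate (not isolated)
6 | tetrahedral lithium adduct of 5 and 4 (racemic transient centre) | CCCCCC(O[Li])(N(C)OC)Cc1cc(OC)cc(O[Li])c1C(=O)OC | intermediate (not isolated)
7 | methyl 2-hydroxy-4-methoxy-6-(2-oxoheptyl)benzoate | CCCCCC(=O)Cc1cc(OC)cc(O)c1C(=O)OC | intermediate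
8 | dipotassium 4-methoxy-2-oxido-6-(2-oxoheptyl)benzoate | CCCCCC(=O)Cc1cc(OC)cc([O-])c1C(=O)[O-].[K+].[K+] | intermediate (not isolated)
9 | 2-hydroxy-4-methoxy-6-(2-oxoheptyl)benzoic acid | CCCCCC(=O)Cc1cc(OC)cc(O)c1C(=O)O | intermediate
10 | 2-methoxy-6-methylbenzoic acid | COc1cccc(C)c1C(=O)O | starting material
11 | tert-butyl 2-methoxy-6-methylbenzoate | COc1cccc(C)c1C(=O)OC(C)(C)C | intermediate
12 | tert-butyl 2-(lithiomethyl)-6-methoxybenzoate | [Li]Cc1cccc(OC)c1C(=O)OC(C)(C)C | intermediate (not isolated)
13 | tert-butyl 2-methoxy-6-pentylbenzoate | CCCCCc1cccc(OC)c1C(=O)OC(C)(C)C | intermediate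
14 | tert-butyl 2-methoxy-6-pentyl-4-(4,4,5,5-tetramethyl-1,3,2-dioxaborolan-2-yl)benzoate | CCCCCc1cc(B2OC(C)(C)C(C)(C)O2)cc(OC)c1C(=O)OC(C)(C)C | intermediate (not isolated)
15 | tert-butyl 4-iodo-2-methoxy-6-pentylbenzoate | CCCCCc1cc(I)cc(OC)c1C(=O)OC(C)(C)C | intermediate
16 | tert-butyl confluentate | CCCCCC(=O)Cc1cc(OC)cc(O)c1C(=O)Oc1cc(CCCCC)c(C(=O)OC(C)(C)C)c(OC)c1 | intermediate
17 | confluentic acid (achiral) | CCCCCC(=O)Cc1cc(OC)cc(O)c1C(=O)Oc1cc(CCCCC)c(C(=O)O)c(OC)c1 | target

## Step count and risks
Total step count: 9.
Longest linear sequence: 5 steps (Steps 1, 3, 4, 8, 9). The B-ring arm (Steps 5, 6, 7, 8, 9) is equally long.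

**Step 8 (most risky).** The salicylate unit may chelate nickel. Iodide 15 may be hydrodeiodinated by the excited photocatalyst and the amine. The C–I bond is only moderately activated, because the ester is twisted out of conjugation. The fallback reverses the polarity of the bond formation, making the acyl–oxygen bond instead of the aryl–oxygen bond. It sets out from 13 and comes back to the route at 16. Compound 13 is borylated as in Step 7 to 14. Instead of being iodinated, 14 is oxidised in the same pot with NaBO3·4H2O in THF/H2O at rt to tert-butyl 4-hydroxy-2-methoxy-6-pentylbenzoate F1. This phenol is then condensed with acid 9 by DCC in toluene at rt (carbodiimide depside esterification) to give 16.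

**Step 3.** The second deprotonation of the electron-rich phenoxide may stay incomplete, and the anion may simply take a proton from 4. The fallback uses the mono-anion of a fully masked toluate and restores the phenol afterwards by chelation-controlled demethylation. It sets out from 2 and comes back at 7.
- Compound 2 is O-methylated (excess MeI, K2CO3, DMF, 60 °C) to methyl 2,4-dimethoxy-6-methylbenzoate F2.
- LDA (1.1 equiv, THF, −78 °C) gives methyl 2-(lithiomethyl)-4,6-dimethoxybenzoate F3, which adds to 4 to give the tetrahedral lithium adduct F4.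
- An HCl quench delivers methyl 2,4-dimethoxy-6-(2-oxoheptyl)benzoate F5.
- BCl3 (CH2Cl2, −78 → 0 °C) then removes only the 2-O-methyl group, which sits in a six-membered boron chelate with the ester carbonyl, and gives 7.

**Step 9.** In acid the ketone enol may attack the aryl ester and expel the B-ring phenol, and the tert-butyl cation may alkylate the electron-rich A ring. The fallback changes the protecting-group plan so that the last step is a neutral hydrogenolysis. It sets out from 15 and comes back at 17.
- Compound 15 is cleaved with TFA/CH2Cl2, harmless at this stage, to 4-iodo-2-methoxy-6-pentylbenzoic acid F6.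
- BnBr and K2CO3 in DMF give benzyl 4-iodo-2-methoxy-6-pentylbenzoate F7.
- Coupling with 9 under the conditions of Step 8 gives benzyl confluentate F8.
- H2 (1 atm) over Pd/C in EtOAc gives 17.

## Further compounds
F1 | step 8 | tert-butyl 4-hydroxy-2-methoxy-6-pentylbenzoate | CCCCCc1cc(O)cc(OC)c1C(=O)OC(C)(C)C
F2 | step 3 | methyl 2,4-dimethoxy-6-methylbenzoate | COC(=O)c1c(C)cc(OC)cc1OC
F3 | step 3 | methyl 2-(lithiomethyl)-4,6-dimethoxybenzoate | [Li]Cc1cc(OC)cc(OC)c1C(=O)OC
F4 | step 3 | tetrahedral lithium adduct of F3 and 4 (racemic transient centre) | CCCCCC(O[Li])(N(C)OC)Cc1cc(OC)cc(OC)c1C(=O)OC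
F5 | step 3 | methyl 2,4-dimethoxy-6-(2-oxoheptyl)benzoate | CCCCCC(=O)Cc1cc(OC)cc(OC)c1C(=O)OC
F6 | step 9 | 4-iodo-2-methoxy-6-pentylbenzoic acid | CCCCCc1cc(I)cc(OC)c1C(=O)O
F7 | step 9 | benzyl 4-iodo-2-methoxy-6-pentylbenzoate | CCCCCc1cc(I)cc(OC)c1C(=O)OCc1ccccc1
F8 | step 9 | benzyl confluentate (benzyl 4-[2-hydroxy-4-methoxy-6-(2-oxoheptyl)benzoyloxy]-2-methoxy-6-pentylbenzoate) | CCCCCC(=O)Cc1cc(OC)cc(O)c1C(=O)Oc1cc(CCCCC)c(C(=O)OCc2ccccc2)c(OC)c1
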